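# Proposed total synthesis of the target gibberellin (the 2β,3β-dihydroxy-7,19,20-tricarboxylic acid with the 16-methylene group)

**Retrosynthetic overview**

1. The target gibberellin comes from a tetracyclic 16-ketone with a C2=C3 double bond by late β-face dihydroxylation, methylenation at C16 and ester cleavage. That ketone comes from a bicyclo[3.2.1]octenone cycloadduct by removal of the C11 oxo group and hydration of C15=C16 at C16.
2. Key disconnection, C8–C9 and C12–C13: an intramolecular (4+3) cycloaddition of an oxyallyl cation (C9–C11–C12, carried on C10) onto a cyclopentadiene (ring D: C8, C14, C13, C16, C15, carried on C6).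
3. Enabling feature: ring C (C8, C9, C11, C12, C13, C14) shares the edge C8–C14–C13 with the five-membered ring D, so rings C/D are the bicyclo[3.2.1]oct-6-ene of a cyclopentadiene plus a three-carbon cation (bridge C9–C11–C12). C8–C9 also lies in ring B, so the three-atom tether C10–C5–C6 closes ring B in the same event.
4. The precursor is a ring A cyclohexene from a Diels–Alder reaction of methyl penta-2,4-dienoate with cis-aconitic anhydride (fixes C4, C5, C10). The two arms are grown by diazoketone chemistry and an aldol/dehydration with cyclopent-2-enone.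
5. Ring order: A (step 1); D brought in as cyclopent-2-enone (step 9) and converted to the diene (step 10); B and C together in step 11, ring C closing with the C12–C13 bond.

Key step: step 11

**Remarks on the chemistry**

- Locants in names are gibberellane numbers: ring A = C1–C5, C10; ring B = C5, C6, C8, C9, C10; ring C = C8, C9, C11–C14; ring D = C8, C13–C16. C7, C19 and C20 are the carboxyl carbons on C6, C4 and C10; C17 is the exocyclic methylene carbon; C18 is the methyl group. α is the face of C19 and C20; β is the face of C18 and of the hydrogens on C5 and C9.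
- Assumption: all compounds before the resolution (step 5) are racemic; their SMILES show the enantiomer that is carried on.
- The aldol adduct and the cyclopentadiene made in steps 9 and 10 are mixtures at C6 (and, for the diene, of 1,5-hydrogen-shift tautomers); the reactive tautomer is drawn and C6 is left unspecified.

**Route**

Step 1
Reactants: 1 methyl (2E)-penta-2,4-dienoate; 2 cis-aconitic anhydride
Product: 3 rac-anhydride acid (ring A adduct with the C4 ester and the C5 and C10 carbonyl groups all cis)
Conditions: toluene, BHT (cat.), 95 °C, sealed tube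
Reagents that add atoms: none
Why: Thermal Diels–Alder reaction; endo addition of the anhydride to the E-diene should place the C4 ester and both anhydride carbonyls (on C5 and C10) all cis, and the substituted dienophile carbon should bond to the unsubstituted diene terminus (C1–C10, C4–C5) on steric and frontier-orbital grounds; the adduct is racemic.

Step 2
Reactants: 3 rac-anhydride acid
Product: 6 rac-chloromethyl ketone anhydride, via acid chloride 4 (not isolated), via diazoketone 5 (not isolated)
Conditions: (COCl)2, DMF (cat.), CH2Cl2, 0 °C → rt; CH2N2 (3 equiv), Et2O, 0 °C; then HCl (4 M in dioxane), 0 °C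
Reagents that add atoms: diazomethane, C=[N+]=[N-]; hydrogen chloride, Cl
Why: Acid chloride formation, acylation of diazomethane and hydrochlorination of the diazoketone (Nierenstein-type chloromethyl ketone synthesis) should convert only the free CH2CO2H arm, the anhydride being inert to these reagents; no stereocentre is touched.

Step 3
Reactants: 6 rac-chloromethyl ketone anhydride
Product: 7 rac-chloroketone acid with the C5 carboxyl as 2-(trimethylsilyl)ethyl ester
Conditions: Me3SiCH2CH2OH (5 equiv), toluene, 90 °C
Reagents that add atoms: 2-(trimethylsilyl)ethanol, C[Si](C)(C)CCO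
Why: Alcoholysis of the unsymmetrical succinic anhydride should occur at the carbonyl on tertiary C5 and not at the one on quaternary C10; no base is used, so the α-chloroketone survives.

Step 4
Reactants: 7 rac-chloroketone acid
Product: 8 rac-chloro ketal acid
Conditions: HC(OMe)3, MeOH, TsOH·H2O (5 mol %), rt
Reagents that add atoms: trimethyl orthoformate, COC(OC)OC; methanol, CO
Why: Acid-catalysed ketalisation with an orthoformate as water scavenger masks the chloroketone as a dimethyl ketal that cannot enolise; the hindered tertiary acid should not be esterified under these mild conditions.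

Step 5
Reactants: 8 rac-chloro ketal acid
Product: 9 chloro ketal acid as the single enantiomer
Conditions: 1-phenylethylamine (0.55 equiv; one enantiomer, selected for 9), EtOAc/i-PrOH, fractional crystallisation of the salt; then 10% aq. citric acid, 0 °C
Reagents that add atoms: none
Why: Classical resolution by crystallisation of a diastereomeric ammonium salt of the free C20 acid; the amine enantiomer is chosen so that the salt of the wanted acid is the less soluble one.

Step 6
Reactants: 9 chloro ketal acid
Product: 11 C4-methylated triester, via lithium carboxylate 10 (not isolated)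
Conditions: LiN(i-Pr)2 (2.3 equiv), THF/DMPU, −78 °C; MeI (6 equiv), −78 °C → rt
Reagents that add atoms: iodomethane, CI
Why: Ester enolate alkylation through the dianion: after the carboxylate, the base should remove the allylic C4–H α to the methyl ester, and the dienolate should be C-methylated at C4 anti to the C5 ester and to the axial C20 carboxylate (equatorial attack), which sets the C4 quaternary centre with C18 β; the excess MeI then esterifies the carboxylate.

Step 7
Reactants: 11 C4-methylated triester
Product: 12 C5 carboxylic acid
Conditions: Bu4NF, THF, 0 °C → rt; then cold 0.5 M HCl work-up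
Reagents that add atoms: none
Why: Fluoride-induced β-elimination cleaves only the 2-(trimethylsilyl)ethyl ester; the methyl esters, the ketal and the neopentyl-type chloride should be untouched.

Step 8
Reactants: 12 C5 carboxylic acid
Product: 15 homologated triester (C5–CH2–CO2Me), via acid chloride 13 (not isolated), via diazoketone 14 (not isolated)
Conditions: 1-chloro-N,N,2-trimethylprop-1-en-1-amine, CH2Cl2, 0 °C; CH2N2 (3 equiv), Et2O, 0 °C; then PhCO2Ag (10 mol %), Et3N, MeOH, rt
Reagents that add atoms: diazomethane, C=[N+]=[N-]; methanol, CO
Why: Arndt–Eistert homologation; the neutral chloro-enamine spares the ketal, and the Wolff rearrangement in MeOH should give the methyl ester with retention at the migrating C5, inserting C6.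

Step 9
Reactants: 15 homologated triester; 16 cyclopent-2-en-1-one
Product: 17 aldol adduct (tertiary allylic alcohol)
Conditions: LiN(i-Pr)2 (1.1 equiv), THF, −78 °C; CeCl3 (1.2 equiv), −78 °C; then 16; AcOH quench at −78 °C
Reagents that add atoms: none
Why: Aldol-type 1,2-addition of the ester enolate, made less basic and more oxophilic by CeCl3, to the enone carbonyl; the C6 methylene is the only enolisable position, and the new centres do not matter (the carbinol carbon becomes sp2 in step 10, C6 is epimerisable).

Step 10
Reactants: 17 aldol adduct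
Product: 18 cyclopentadienyl chloroketone
Conditions: 1 M HCl, THF/H2O, 0 °C → rt
Reagents that add atoms: water, O
Why: Acid-catalysed hydrolysis of the α-chloro dimethyl ketal together with dehydration of the tertiary allylic alcohol through its allyl cation should give the cyclopentadiene, whose tautomers interconvert by 1,5-hydrogen shifts.

Step 11
Reactants: 18 cyclopentadienyl chloroketone
Product: 20 tetracyclic cycloadduct, via oxyallyl cation 19 (not isolated)
Conditions: Et3N (3 equiv, slow addition), CF3CH2OH, 0.01 M, 40 °C
Reagents that add atoms: none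
Why: Et3N enolises the chloroketone toward C9 and chloride leaves in the ionising solvent to give the oxyallyl cation 19, which adds across C8 and C13 of the 1-substituted cyclopentadiene tautomer in a (4+3) cycloaddition (concerted, or stepwise with the C8–C9 bond first and ring C closing last); the closest known type is the Föhlisch α-haloketone/amine/trifluoroethanol (4+3) cycloaddition of cyclopentadiene and its intramolecular variants with three-atom tethers to dienes and furans. Ring B closes by the C8–C9 bond as a five-membered ring over the tether C10–C5–C6, and ring C closes by the C12–C13 bond as the six-membered ring C8–C9–C11–C12–C13–C14 of a bicyclo[3.2.1]oct-6-en-3-one whose one-carbon bridge C14 and etheno bridge C15=C16 are ring D. C9 is set relative to C8 and C13 by the ring fusion: ring B is already trans-fused to ring A and a cyclopentane tolerates a second trans fusion poorly, so it should fuse cis to ring C, with C10 on the face of ring C away from the etheno bridge and the hydrogen on C9 on the side of C15=C16, as in the target. Which pair of faces reacts relative to ring A is decided at C5/C6: C6 equilibrates under Et3N before closure (its C–H is activated by the ester and the diene), and the arrangement should be preferred in which the C7 ester ends trans to C4 on ring B and beside the vinylic C15–H (least allylic strain about C6–C8), so that C14 ends syn to C20 and C15 syn to C7, which sets C6, C8 and C13 together. The step needs cycloaddition to outrun Favorskii rearrangement and solvolytic capture of the cation, which the five-ring-forming tether and high dilution should secure, and it needs the right cyclopentadiene tautomer, which is secured because only the 1-substituted tautomer can reach the cation while the others feed it by 1,5-hydrogen shifts.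

Step 12
Reactants: 20 tetracyclic cycloadduct
Product: 22 11-deoxo diene triester, via tosylhydrazone 21 (not isolated)
Conditions: TsNHNH2, MeOH, 50 °C; then catecholborane, CHCl3, 0 °C; NaOAc·3H2O, 60 °C
Reagents that add atoms: none
Why: Deoxygenation of the C11 ketone by catecholborane reduction of its tosylhydrazone (Kabalka variant of the Caglioti reaction), mild enough to leave the esters, both alkenes and the adjacent C9 centre untouched.

Step 13
Reactants: 22 11-deoxo diene triester
Product: 24 16-exo alcohol, via alkylborane 23 (not isolated)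
Conditions: 9-BBN (1.3 equiv), THF, 0 °C → rt; then NaOH (3 M), H2O2 (30%), 0 °C
Reagents that add atoms: hydrogen peroxide, OO
Why: Brown hydroboration–oxidation; 9-BBN should add only to the strained C15=C16 bond (the cyclohexene bond beside quaternary C4 is far slower), from the face of the C14 bridge and with boron on C16, away from quaternary C8; oxidation with retention gives the 16-exo alcohol, whose configuration is lost in step 14.

Step 14
Reactants: 24 16-exo alcohol
Product: 25 16-ketone with the C2=C3 double bond
Conditions: Dess–Martin periodinane, CH2Cl2, rt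
Reagents that add atoms: none
Why: Dess–Martin oxidation of the secondary alcohol under neutral conditions; no stereocentre is affected.

Step 15
Reactants: 25 16-ketone
Product: 26 2β,3β-diol 16-ketone
Conditions: OsO4 (2 mol %), N-methylmorpholine N-oxide, acetone/H2O, rt
Reagents that add atoms: 4-methylmorpholine N-oxide, C[N+]1([O-])CCOCC1; water, O
Why: Upjohn dihydroxylation; syn addition should occur from the β face because the α face of ring A is covered by the axial C19 and C20 ester groups, which sets C2 and C3.

Step 16
Reactants: 26 2β,3β-diol 16-ketone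
Product: 27 trimethyl ester of the target gibberellin
Conditions: Zn, CH2Br2, TiCl4, THF/CH2Cl2, 0 °C → rt
Reagents that add atoms: dibromomethane, BrCBr
Why: Lombardo methylenation; the non-basic Zn/CH2Br2/TiCl4 reagent should convert the ketone into the exocyclic methylene without retro-aldol epimerisation at C3 or enolisation at C6.

Step 17
Reactants: 27 trimethyl ester of the target gibberellin
Product: 28 target gibberellin
Conditions: NaSEt (12 equiv), DMF, 80 °C; then 1 M HCl
Reagents that add atoms: none
Why: Nucleophilic demethylation of the three methyl esters by thiolate attack at the O-methyl carbon (bimolecular substitution), which is insensitive to the hindrance at C4 and C10 and avoids hydroxide (retro-aldol at the 3-hydroxy-4-carboxylate) and acid (alkene migration).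

**Compound list**

1 | methyl (2E)-penta-2,4-dienoate | C=C/C=C/C(=O)OC | starting material
2 | cis-aconitic anhydride, 2-(2,5-dioxo-2,5-dihydrofuran-3-yl)acetic acid | OC(=O)CC1=CC(=O)OC1=O | starting material
3 | rac-2-[4-(methoxycarbonyl)-1,3-dioxo-1,3,3a,4,7,7a-hexahydro-2-benzofuran-7a-yl]acetic acid, ring substituents at 3a, 4 and 7a all cis | OC(=O)C[C@]12CC=C[C@@H](C(=O)OC)[C@H]1C(=O)OC2=O | intermediate
4 | acid chloride of 3 | ClC(=O)C[C@]12CC=C[C@@H](C(=O)OC)[C@H]1C(=O)OC2=O | intermediate (not isolated)
5 | diazomethyl ketone from 4 | [N-]=[N+]=CC(=O)C[C@]12CC=C[C@@H](C(=O)OC)[C@H]1C(=O)OC2=O | intermediate (not isolated)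
6 | rac-methyl 7a-(3-chloro-2-oxopropyl)-1,3-dioxo-1,3,3a,4,7,7a-hexahydro-2-benzofuran-4-carboxylate, all-cis | ClCC(=O)C[C@]12CC=C[C@@H](C(=O)OC)[C@H]1C(=O)OC2=O | intermediate
7 | rac-1-(3-chloro-2-oxopropyl)-5-(methoxycarbonyl)-6-{[2-(trimethylsilyl)ethoxy]carbonyl}cyclohex-3-ene-1-carboxylic acid, the three carbonyl groups cis | ClCC(=O)C[C@]1(C(=O)O)CC=C[C@@H](C(=O)OC)[C@H]1C(=O)OCC[Si](C)(C)C | intermediate
8 | rac-1-(3-chloro-2,2-dimethoxypropyl)-5-(methoxycarbonyl)-6-{[2-(trimethylsilyl)ethoxy]carbonyl}cyclohex-3-ene-1-carboxylic acid, the three carbonyl groups cis | ClCC(OC)(OC)C[C@]1(C(=O)O)CC=C[C@@H](C(=O)OC)[C@H]1C(=O)OCC[Si](C)(C)C | intermediate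
9 | the same acid as a single enantiomer (C4 ester, C5 ester and C10 carboxyl on the α face) | ClCC(OC)(OC)C[C@]1(C(=O)O)CC=C[C@@H](C(=O)OC)[C@H]1C(=O)OCC[Si](C)(C)C | intermediate
10 | lithium carboxylate of the C4-methylated acid (C18 β, C19 α) | ClCC(OC)(OC)C[C@]1(C([O-])=O)CC=C[C@@](C)(C(=O)OC)[C@H]1C(=O)OCC[Si](C)(C)C.[Li+] | intermediate (not isolated)
11 | 1,3-dimethyl 2-[2-(trimethylsilyl)ethyl] 3-(3-chloro-2,2-dimethoxypropyl)-1-methylcyclohex-5-ene-1,2,3-tricarboxylate, the three ester groups cis | ClCC(OC)(OC)C[C@]1(C(=O)OC)CC=C[C@@](C)(C(=O)OC)[C@H]1C(=O)OCC[Si](C)(C)C | intermediate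
12 | 6-(3-chloro-2,2-dimethoxypropyl)-2,6-bis(methoxycarbonyl)-2-methylcyclohex-3-ene-1-carboxylic acid, the three carbonyl groups cis | ClCC(OC)(OC)C[C@]1(C(=O)OC)CC=C[C@@](C)(C(=O)OC)[C@H]1C(=O)O | intermediate
13 | acid chloride of 12 | ClCC(OC)(OC)C[C@]1(C(=O)OC)CC=C[C@@](C)(C(=O)OC)[C@H]1C(=O)Cl | intermediate (not isolated)
14 | diazomethyl ketone from 13 | ClCC(OC)(OC)C[C@]1(C(=O)OC)CC=C[C@@](C)(C(=O)OC)[C@H]1C(=O)C=[N+]=[N-] | intermediate (not isolated)
15 | dimethyl 1-(3-chloro-2,2-dimethoxypropyl)-6-(2-methoxy-2-oxoethyl)-5-methylcyclohex-3-ene-1,5-dicarboxylate, both ring esters cis to the C6 side chain | ClCC(OC)(OC)C[C@]1(C(=O)OC)CC=C[C@@](C)(C(=O)OC)[C@H]1CC(=O)OC | intermediate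
16 | cyclopent-2-en-1-one | O=C1C=CCC1 | starting material
17 | aldol adduct of 15, with a 1-hydroxycyclopent-2-en-1-yl group on C6 (epimers at C6 and at the carbinol carbon) | ClCC(OC)(OC)C[C@]1(C(=O)OC)CC=C[C@@](C)(C(=O)OC)[C@H]1C(C(=O)OC)C1(O)C=CCC1 | intermediate
18 | dimethyl 1-(3-chloro-2-oxopropyl)-6-[1-(cyclopenta-1,3-dien-1-yl)-2-methoxy-2-oxoethyl]-5-methylcyclohex-3-ene-1,5-dicarboxylate (C6 epimers, diene tautomers; reactive tautomer drawn) | ClCC(=O)C[C@]1(C(=O)OC)CC=C[C@@](C)(C(=O)OC)[C@H]1C(C(=O)OC)C1=CC=CC1 | intermediate
19 | oxyallyl cation (2-oxidoallyl cation over C9–C11–C12) derived from 18 | C=C([O-])[CH+][C@]1(C(=O)OC)CC=C[C@@](C)(C(=O)OC)[C@H]1C(C(=O)OC)C1=CC=CC1 | intermediate (not isolated)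
20 | tetracyclic cycloadduct: 17-nor-gibberellane 7,19,20-trimethyl ester with 11-oxo group and C2=C3 and C15=C16 double bonds, configuration at C4, C5, C6, C8, C9, C10, C13 as in the target | C1=C[C@]23C[C@H]1CC(=O)[C@H]2[C@]1(C(=O)OC)CC=C[C@@](C)(C(=O)OC)[C@H]1[C@@H]3C(=O)OC | intermediate
21 | C11 tosylhydrazone of 20 | C1=C[C@]23C[C@H]1CC(=NNS(=O)(=O)c4ccc(C)cc4)[C@H]2[C@]1(C(=O)OC)CC=C[C@@](C)(C(=O)OC)[C@H]1[C@@H]3C(=O)OC | intermediate (not isolated)
22 | 11-deoxo diene triester (C2=C3 and C15=C16) | C1=C[C@]23C[C@H]1CC[C@H]2[C@]1(C(=O)OC)CC=C[C@@](C)(C(=O)OC)[C@H]1[C@@H]3C(=O)OC | intermediate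
23 | C16 alkylborane (B-alkyl-9-borabicyclo[3.3.1]nonane, boron exo on C16) | C12CCCC(CCC1)B2[C@@H]1C[C@]23C[C@H]1CC[C@H]2[C@]1(C(=O)OC)CC=C[C@@](C)(C(=O)OC)[C@H]1[C@@H]3C(=O)OC | intermediate (not isolated)
24 | 16-exo alcohol (OH syn to the C14 bridge), C2=C3 retained | O[C@@H]1C[C@]23C[C@H]1CC[C@H]2[C@]1(C(=O)OC)CC=C[C@@](C)(C(=O)OC)[C@H]1[C@@H]3C(=O)OC | intermediate
25 | 17-nor-16-oxo triester with C2=C3 double bond | O=C1C[C@]23C[C@H]1CC[C@H]2[C@]1(C(=O)OC)CC=C[C@@](C)(C(=O)OC)[C@H]1[C@@H]3C(=O)OC | intermediate
26 | 2β,3β-dihydroxy-17-nor-16-oxo triester | O=C1C[C@]23C[C@H]1CC[C@H]2[C@]1(C(=O)OC)C[C@H](O)[C@H](O)[C@@](C)(C(=O)OC)[C@H]1[C@@H]3C(=O)OC | intermediate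
27 | trimethyl ester of the target gibberellin (trimethyl 2β,3β-dihydroxygibberell-16-ene-7,19,20-trioate) | C=C1C[C@]23C[C@H]1CC[C@H]2[C@]1(C(=O)OC)C[C@H](O)[C@H](O)[C@@](C)(C(=O)OC)[C@H]1[C@@H]3C(=O)OC | intermediate
28 | target gibberellin: 2β,3β-dihydroxygibberell-16-ene-7,19,20-trioic acid (C18 methyl β on C4, hydrogens on C5 and C9 β, C7 carboxyl β on C6) | C=C1C[C@]23C[C@H]1CC[C@H]2[C@]1(C(=O)O)C[C@H](O)[C@H](O)[C@@](C)(C(=O)O)[C@H]1[C@@H]3C(=O)O | target

**Step count and risks**

Total step count: 17. Longest linear sequence: 17 steps (1 + 2 → 28; 16 enters at step 9).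

Steps most likely to fail:

1. Step 11 (key cycloaddition). If the closure runs stepwise, ring C may close with the substituents on C9 interchanged, that is with poor facial selectivity at the cation terminus. Fallback (thermodynamic instead of kinetic control at C9): from 18 the cycloaddition is run as in step 11, and the C9 epimer of the cycloadduct F1, if it forms, is not separated. The crude adduct is equilibrated with NaOMe (0.2 equiv) in MeOH at rt through the C9–C11 enolate. In this epimer ring B would be trans-fused to ring A and to ring C at once, so it should relax to the cis-fused isomer. C6, which is also enolisable, should settle with the ester trans to C4. The route is rejoined at 20.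

2. Step 9 (aldol addition to cyclopent-2-enone). The hindered C6 enolate may add in the 1,4 sense, or the adduct may revert by retro-aldol cleavage on work-up. Fallback (vinylogous-ester addition with carbonyl transposition in place of the direct aldol, Stork–Danheiser sequence): from 15, the lithium enolate (LiN(i-Pr)2, THF, −78 °C) is added to 3-ethoxycyclopent-2-en-1-one, whose β-carbon is deactivated toward conjugate addition, to give the 1,2-adduct F2. This is not isolated but hydrolysed with aqueous oxalic acid at 0 °C, with loss of ethanol, to the 3-substituted cyclopent-2-en-1-one F3, the ketal staying intact. Luche 1,2-reduction (NaBH4, CeCl3·7H2O, MeOH, 0 °C) gives the allylic alcohol F4. With 1 M HCl in THF/H2O this loses water and the two ketal methanols and comes back to the route at 18.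

3. Step 13 (hydroboration). Boron may be delivered to C15 as well as C16, or the ring A double bond may be attacked. Fallback (electrophilic hydration in place of hydroboration): from 22, oxymercuration with Hg(OAc)2 in THF/H2O is used. Water should open the mercurinium ion of the strained C15=C16 bond at C16, the carbon remote from quaternary C8, from the face of the C14 bridge, to give the 16-hydroxy-15-(acetoxymercurio) adduct F5. Demercuration with NaBH4/NaOH replaces mercury by hydrogen, and the route is rejoined at 24.

**Further compounds**

F1 | step 11 | C9 epimer of cycloadduct 20 | C1=C[C@]23C[C@H]1CC(=O)[C@@H]2[C@]1(C(=O)OC)CC=C[C@@](C)(C(=O)OC)[C@H]1[C@@H]3C(=O)OC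
F2 | step 9 | 1,2-adduct of the enolate of 15 with 3-ethoxycyclopent-2-en-1-one (3-ethoxy-1-hydroxycyclopent-2-en-1-yl group on C6; epimers) | ClCC(OC)(OC)C[C@]1(C(=O)OC)CC=C[C@@](C)(C(=O)OC)[C@H]1C(C(=O)OC)C1(O)C=C(OCC)CC1
F3 | step 9 | 3-substituted cyclopent-2-en-1-one carrying the chloro ketal arm (C6 epimers) | ClCC(OC)(OC)C[C@]1(C(=O)OC)CC=C[C@@](C)(C(=O)OC)[C@H]1C(C(=O)OC)C1=CC(=O)CC1
F4 | step 9 | allylic alcohol from 1,2-reduction of F3 (epimers) | ClCC(OC)(OC)C[C@]1(C(=O)OC)CC=C[C@@](C)(C(=O)OC)[C@H]1C(C(=O)OC)C1=CC(O)CC1
F5 | step 13 | 16-exo-hydroxy-15-exo-(acetoxymercurio) adduct of 22 (C15 configuration immaterial, drawn exo) | O[C@@H]1[C@H]([Hg]OC(C)=O)[C@]23C[C@H]1CC[C@H]2[C@]1(C(=O)OC)CC=C[C@@](C)(C(=O)OC)[C@H]1[C@@H]3C(=O)OC
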